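## Structural features

The target 27 is a sesquineolignan in which two five-membered oxygen heterocycles are joined through a benzene ring. A tetrahydrofuran (O1, C2–C5; these locants are used for every intermediate) is bonded at C2 to C5' of the benzo ring (ring A) of a 7'-methoxy-2',3'-dihydrobenzofuran (O1', C2', C3'). C3 carries CH2OH, C4 a tertiary hydroxyl and a 4-hydroxy-3-methoxybenzyl group, C2' a second guaiacyl ring and C3' another CH2OH.

C2 (R), C3 (R) and C4 (S) are contiguous, with H2, H3 and OH4 on one face, so the aryl, hydroxymethyl and benzyl groups are all cis on the other. C2' (R) and C3' (R) are adjacent and cis, and ring A separates them from C2, so neither set of centres can control the other.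

Both benzylic C–O bonds (C2–O1 and C2'–O1') lie para to an oxygen substituent. They ionise under acid or, once the phenol is free, under base, which would turn the crowded cis arrangements into the more stable trans ones; the free guaiacyl phenols are also oxidisable.

The real difficulty is the all-cis C2–C3–C4 triad with its quaternary carbinol, which must be made in one absolute sense without help from the remote dihydrobenzofuran and without stressing the benzylic ethers.

The key step exploits the fact that O1, C2, C3, C4 and C5 with both side chains map onto a fully substituted butenolide, O1–C5(=O)–C4(benzyl)=C3(CH2Si)–C2(H)(aryl), whose only stereocentre is C2. The C2 oxygen of an open-chain propargylic alcohol steers carbon to C3 and the carboxyl carbon C5 to C4, and in the ring the C2 aryl group then shields one face for the entry of H3 and OH4.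

On descriptors: the C2 centre reads S in 15, 20 and 21 and R from 22 onwards, and C3' reads S in 8 and R afterwards. Nothing changes in space; only the CIP ranks of the neighbours change.

## Logic of the disconnections

27 ⇒ 25. The three O–Si bonds are restored and the C–O bond of the C3 hydroxymethyl group is exchanged for C–Si. Phenols and the primary alcohol must stay masked through organometallic, enolate and Lewis-acid steps, and silicon is the form in which a hydroxymethyl carbanion can be delivered. The gain is a precursor with a single free hydroxyl (OH4). The demand is a fluoride/peroxide sequence mild enough for two benzylic ethers and two guaiacyl rings.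

25 ⇒ 23 (through 24). The two C5–H bonds are cut and C5 returns to the carboxyl level. A C5 carbonyl is what makes C4 enolisable and is what a carboxylation delivers. The demand is a two-stage reduction of C=O to CH2 cold enough that C2–O1 does not ionise.

23 ⇒ 22. The C4–OH bond is cut. Oxygen can be put on a lactone enolate, and the C3 and C2 substituents both sit on one face of 22. This removes the quaternary stereocentre. The forward step must bring oxygen in anti to the C3 silylmethyl group, and the base must leave C2 alone.

22 ⇒ 21. The C3–H and C4–H bonds are cut to give the C3=C4 alkene. Two stereocentres disappear and C2 is the only one left on this ring. The forward hydrogenation must add both hydrogens from the face opposite the C2 aryl group without hydrogenolysis of C2–O1 and without touching the arenes.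

21 ⇒ 15 + 17 + 18. Three bonds are cut: C3–CH2(Si), C4–C5 and O1–C5. All three, and the alkene geometry, can be made in one flask under the direction of the C2 oxygen. A cyclic tetrasubstituted alkene is reduced to an open-chain alkynol, a one-carbon silicon reagent and a one-carbon electrophile. The forward step must put carbon on C3 and the metal on C4 in an anti sense and must not disturb C2.

15 ⇒ 11 + 14. The C2–C3 bond is cut. It divides the molecule into halves of similar size and is the only bond whose formation creates C2. The demand is reagent-controlled facial selectivity, because the stereocentres of 11 are too far away to help.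

14 ⇒ 12 + 13, 12 ⇒ 3 ⇒ 2 ⇒ 1, and 17 ⇒ 16. The benzylic C–C(sp) bond, the C–Br bond and the C–Mg bond are cut. Everything on this side comes from one cheap aromatic aldehyde, and 3 is used twice (for 12 and for 5). The forward coupling must avoid isomerisation of the skipped aryl alkyne.

11 ⇒ 10 ⇒ 9 ⇒ 8. Only functional groups change: one O–Si bond, the aldehyde/alcohol level on ring A, and two ester reductions. The ring-forming step needs an ester on C3' and tolerates one on ring A. The reduction must be non-basic (the cis ester is epimerisable) and the oxidation must pick the benzylic alcohol.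

8 ⇒ 7. The C2'–C3' bond is cut. A carbene C–H insertion makes both dihydrobenzofuran stereocentres, cis, from an achiral ether. The demand is catalyst-controlled cis- and enantioselectivity.

7 ⇒ 5 + 6 and 5 ⇒ 4 + 3. The aryl–C(diazo) bond and the O–CH2 bond are cut. 4 already has the full ring A pattern: a carboxyl carbon where C2 will attach, iodine where C3' will attach, and the hydroxyl that becomes O1'. Both couplings must be mild enough to keep the aryl silyl ether.

## Other disconnections considered

Alternative 1: The cut is C2–C3 and O1–C5 at the lactone level, with C4 left as an exocyclic methylene. In the forward step 11 reacts with the γ-(silyloxymethyl) allylboronate A2 under a chiral acid (a chiral diol·SnCl4 complex or a BINOL-derived phosphoric acid) through a closed six-membered transition state, and the boron alkoxide lactonises to A1.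
- In favour: C2 and C3 are made together and their cis relationship follows stereospecifically from the alkene geometry of A2. The hydroxymethyl group arrives as a silyl ether at its final oxidation level. No tetrasubstituted alkene has to be hydrogenated and no C–Si bond oxidised.
- Against: A2 is deactivated by its ester and needs strong acid activation, while 11 is an electron-rich aldehyde, so A1 is liable to ionise at C2–O1 and drift to trans under the conditions that form it. Catalytic enantiocontrol for this pairing is not established. A1 still lacks the benzyl carbon on C4, so the aryl group and OH4 must be added across the exocyclic alkene afterwards (for instance epoxidation anti to the C3 substituent and opening at CH2 by an arylcopper reagent) on a base-sensitive α-methylene lactone.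
- Comparison: for the C2/C3 relay Alternative 1 is the better plan (one step against alkynylation, carbometalation and hydrogenation) and it is about two steps shorter after 11. It is the equal of the chosen plan in that OH4 is directed by the C3 substituent in both, and both key steps are stereospecific through a cyclic, metal-organised arrangement. The chosen plan is stronger where Alternative 1 is weakest: its enantio-determining step is a separate carbonyl addition, the ring closes without exposing a benzylic lactone to strong acid, and both side chains are in place when the ring closes.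

Alternative 2: The cut is C2'–C3' of the dihydrobenzofuran, made last. The diazo ester A4, which already contains the complete silylated tetrahydrofuran, is decomposed by Rh2(S-PTTL)4 or its enantiomer, and the carbenoid inserts into the O-benzylic C–H bond to give A3.
- In favour: the ring closure is the same reaction as step 5, so mechanism and precedent are equal. The fragile cis-dihydrobenzofuran would not have to survive the Grignard reagent, the hydrogenation, the enolate or BF3·OEt2, which is a point on which this alternative is better.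
- Against: the carbenoid of A4 meets, besides the intended CH2, the doubly activated C2–H and the C5–H2 of the tetrahydrofuran, so site selectivity is less secure than in 7. The handle for the diazo ester on ring A would have to pass through the butenolide chemistry, where an aryl iodide is at risk from the Grignard reagent and from hydrogenation, and an arylacetate from every basic step. OH4 needs its own protecting group. The epimerisable cis ester must be reduced on the most valuable intermediate.
- Comparison: the step count is about the same, but the sequence is fully linear and its least reliable operations (diazo installation, insertion, ester reduction) come at the end. The chosen plan runs them first on simple material.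

Alternative 3: The cut is O1'–C2'. The phenol of the diol A6 displaces its Mitsunobu-activated benzylic hydroxyl with inversion to give A5; the two stereocentres of A6 would come from an auxiliary-controlled syn aldol reaction.
- In favour: the configuration comes from an aldol reaction whose sense is predictable, which is better than the catalyst-controlled insertion of step 5, whose sense has to be confirmed. No diazo compound or rhodium is needed. A5 is one acetal hydrolysis from 11, so this alternative would feed the same key step and replaces only steps 3–8.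
- Against: the benzylic alcohol is para to an oxygen and its activated form can ionise, after which inversion is no longer guaranteed (the pivalate is there to slow this). The arylacetyl unit, the auxiliary, two phenol protecting groups and the acetal each cost steps: roughly ten to reach 11 against six.
- Comparison: the two closures are equal in being kinetically controlled and free of base that could epimerise the cis ring. The alternative is better on predictability, the chosen plan on step economy.

Key step: step 13

Abbreviations used in names: TBS = tert-butyldimethylsilyl; G = 4-[(tert-butyldimethylsilyl)oxy]-3-methoxyphenyl; DHB = (2R,3R)-2-G-3-{[(tert-butyldimethylsilyl)oxy]methyl}-7-methoxy-2,3-dihydro-1-benzofuran-5-yl.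

Remark: 4 is taken to be a catalogue compound; if it must be made, iodination of methyl vanillate supplies it in one extra step that does not lie on the longest sequence.

Step 1
Reactants: 1 vanillin (4-hydroxy-3-methoxybenzaldehyde)
Product: 2 4-[(tert-butyldimethylsilyl)oxy]-3-methoxybenzaldehyde
Conditions: TBSCl, imidazole, DMF, rt
Reagents that add atoms: tert-butyldimethylsilyl chloride, CC(C)(C)[Si](C)(C)Cl
Why: Imidazole-promoted silylation of the phenol gives an aryl silyl ether that withstands hydride, organozinc, Grignard and enolate chemistry and is removed by fluoride at the end.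

Step 2
Reactants: 2 4-[(tert-butyldimethylsilyl)oxy]-3-methoxybenzaldehyde
Product: 3 {4-[(tert-butyldimethylsilyl)oxy]-3-methoxyphenyl}methanol
Conditions: NaBH4, MeOH, 0 °C
Reagents that add atoms: none
Why: Borohydride reduction of the aldehyde; the aryl silyl ether is stable to NaBH4 in cold methanol for the short reaction time.

Step 3
Reactants: 4 methyl 4-hydroxy-3-iodo-5-methoxybenzoate; 3 {4-[(tert-butyldimethylsilyl)oxy]-3-methoxyphenyl}methanol
Product: 5 methyl 4-(G-methoxy)-3-iodo-5-methoxybenzoate
Conditions: PPh3, DIAD, THF, 0 °C → rt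
Reagents that add atoms: none
Why: Mitsunobu etherification: the para ester makes phenol 4 acidic enough to protonate the betaine, and the primary benzylic alcohol is displaced under neutral conditions, which avoids carbonate bases that could strip the aryl silyl ether.

Step 4
Reactants: 5 methyl 4-(G-methoxy)-3-iodo-5-methoxybenzoate; 6 ethyl diazoacetate
Product: 7 ethyl 2-diazo-2-[2-(G-methoxy)-3-methoxy-5-(methoxycarbonyl)phenyl]acetate
Conditions: Pd(PPh3)4 (5 mol%), Ag2CO3, Et3N, toluene, rt
Reagents that add atoms: none
Why: Palladium-catalysed cross-coupling of an aryl iodide with the C–H bond of a diazo ester (oxidative addition, base- and silver-assisted palladation of the diazo carbon, reductive elimination) keeps the diazo group and gives the donor/acceptor diazo compound in one step; the benzoate and silyl ether are inert.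

Step 5
Reactants: 7 ethyl 2-diazo-2-[2-(G-methoxy)-3-methoxy-5-(methoxycarbonyl)phenyl]acetate
Product: 8 3-ethyl 5-methyl (2R,3S)-2-G-7-methoxy-2,3-dihydro-1-benzofuran-3,5-dicarboxylate (2,3-cis)
Conditions: Rh2(S-PTTL)4 (1 mol%), toluene, −60 °C
Reagents that add atoms: none
Why: The dirhodium carboxylate forms a donor/acceptor carbenoid that inserts into the electron-rich O-benzylic C–H bond five atoms away (intramolecular 1,5 C–H insertion, concerted three-centre transition state) and gives the kinetic cis ring. The chiral N-phthaloyl-tert-leucinate ligands set C2' and C3' together; the catalyst antipode that gives the 2R,3S ester is used, Rh2(R-PTTL)4 taking its place if the first batch shows the opposite sense. No base is present that could epimerise C3'.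

Step 6
Reactants: 8 3-ethyl 5-methyl (2R,3S)-2-G-7-methoxy-2,3-dihydro-1-benzofuran-3,5-dicarboxylate
Product: 9 [(2R,3R)-2-G-7-methoxy-2,3-dihydro-1-benzofuran-3,5-diyl]dimethanol
Conditions: iBu2AlH (5 equiv), CH2Cl2, −78 → 0 °C; aq. potassium sodium tartrate
Reagents that add atoms: none
Why: Non-basic hydride reduction of both esters; the transient C3' aldehyde is reduced faster than it can enolise, so the cis relationship is kept, and C3' is no longer epimerisable afterwards.

Step 7
Reactants: 9 [(2R,3R)-2-G-7-methoxy-2,3-dihydro-1-benzofuran-3,5-diyl]dimethanol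
Product: 10 (2R,3R)-2-G-3-(hydroxymethyl)-7-methoxy-2,3-dihydro-1-benzofuran-5-carbaldehyde
Conditions: MnO2, CH2Cl2, rt
Reagents that add atoms: none
Why: MnO2 oxidises only the benzylic alcohol on ring A; the saturated primary alcohol on C3' is not activated and stays.

Step 8
Reactants: 10 (2R,3R)-2-G-3-(hydroxymethyl)-7-methoxy-2,3-dihydro-1-benzofuran-5-carbaldehyde
Product: 11 (2R,3R)-2-G-3-{[(tert-butyldimethylsilyl)oxy]methyl}-7-methoxy-2,3-dihydro-1-benzofuran-5-carbaldehyde
Conditions: TBSCl, imidazole, DMF, rt
Reagents that add atoms: tert-butyldimethylsilyl chloride, CC(C)(C)[Si](C)(C)Cl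
Why: Standard silylation of the primary alcohol, so that only one hydroxyl (the future C2–OH) is free in the carbometalation.

Step 9
Reactants: 3 {4-[(tert-butyldimethylsilyl)oxy]-3-methoxyphenyl}methanol
Product: 12 [4-(bromomethyl)-2-methoxyphenoxy](tert-butyl)dimethylsilane
Conditions: CBr4, PPh3, CH2Cl2, 0 °C
Reagents that add atoms: carbon tetrabromide, BrC(Br)(Br)Br
Why: Appel bromination under neutral conditions; the electron-rich benzylic bromide is used at once without storage.

Step 10
Reactants: 12 [4-(bromomethyl)-2-methoxyphenoxy](tert-butyl)dimethylsilane; 13 ethynylmagnesium bromide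
Product: 14 tert-butyl[2-methoxy-4-(prop-2-yn-1-yl)phenoxy]dimethylsilane
Conditions: 13 (3 equiv), CuBr·SMe2 (10 mol%), THF, 0 °C → rt
Reagents that add atoms: none
Why: Copper-catalysed coupling of an alkynyl Grignard reagent with a benzylic bromide; the excess of 13 suppresses double benzylation, and the mild temperature limits isomerisation of the skipped aryl alkyne to the allene.

Step 11
Reactants: 11 (2R,3R)-2-G-3-{[(tert-butyldimethylsilyl)oxy]methyl}-7-methoxy-2,3-dihydro-1-benzofuran-5-carbaldehyde; 14 tert-butyl[2-methoxy-4-(prop-2-yn-1-yl)phenoxy]dimethylsilane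
Product: 15 (1S)-1-DHB-4-G-but-2-yn-1-ol
Conditions: Me2Zn (3 equiv), 14 (3 equiv), (R,R)-ProPhenol (20 mol%), Ph3P=O (40 mol%), toluene, 4 °C
Reagents that add atoms: none
Why: Catalytic enantioselective alkynylation: Me2Zn deprotonates 14 at the alkyne terminus and the alkynylzinc adds to the aldehyde inside the dinuclear zinc–ProPhenol pocket. The new C2 carbinol (S) arises from delivery to the Re face under ligand control, the dihydrobenzofuran centres being too remote to interfere. The ligand antipode is fixed by a Mosher ester check on the first batch, (S,S)-ProPhenol being used if the sense is opposite.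

Step 12
Reactants: 16 (chloromethyl)(isopropoxy)dimethylsilane
Product: 17 [(isopropoxydimethylsilyl)methyl]magnesium chloride (titrated THF solution)
Conditions: Mg turnings, BrCH2CH2Br (cat.), THF, reflux, then 0 °C
Reagents that add atoms: magnesium, [Mg]
Why: Magnesium insertion into the C–Cl bond gives the hydroxymethyl-anion equivalent; the bulky isopropoxy group keeps the reagent from attacking its own silicon.

Step 13
Reactants: 15 (1S)-1-DHB-4-G-but-2-yn-1-ol; 17 [(isopropoxydimethylsilyl)methyl]magnesium chloride; 18 carbon dioxide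
Product: 21 (5S)-5-DHB-3-(G-methyl)-4-{[dimethyl(propan-2-yloxy)silyl]methyl}furan-2(5H)-one, via oxamagnesacycle 19 (not isolated), via hydroxy acid 20 (not isolated)
Conditions: 17 (4 equiv), CuI (20 mol%), THF–toluene, −20 °C → rt; CO2 (1 atm), 0 °C → rt; aq. citric acid, 0 °C
Reagents that add atoms: none
Why: The first equivalent of 17 deprotonates 15; CuI then transmetalates further 17 to a silylmethylcopper species that adds across the alkyne while magnesium stays bound to the alkoxide, so the silylmethyl carbon goes to C3 and the metal to C4 from opposite sides (anti addition), giving the five-membered oxamagnesacycle 19. Carbon dioxide inserts into the C4–Mg bond of 19, and on acidification the C2 hydroxyl of the resulting acid 20 attacks the carboxyl carbon and closes the butenolide by 5-exo-trig acyl substitution with loss of water. The closest known reaction type is the copper-catalysed anti-carbomagnesiation of 2-alkyn-1-ols with carboxylation in the same flask to give 2(5H)-furanones; (trimethylsilyl)methyl Grignard reagents are known to add to propargyl alcohol in this way. No stereocentre is formed: C2 is carried through unchanged because its C–O and C–H bonds take no part and the lactone appears only at the acidic quench, after all basic species are destroyed. The step needs regioselectivity (carbon to C3) and anti stereoselectivity, since only then is the carboxyl group cis to the C2 oxygen and able to lactonise; both are secured by the alkoxide, because the chelate can form only with magnesium on C4 cis to the carbinol carbon. The Si–OiPr group is a spectator: exchange to silanol or disiloxane on work-up does no harm, since all these forms are oxidised in step 18.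

Step 14
Reactants: 21 (5S)-5-DHB-3-(G-methyl)-4-{[dimethyl(propan-2-yloxy)silyl]methyl}furan-2(5H)-one
Product: 22 (3R,4S,5R)-5-DHB-3-(G-methyl)-4-{[dimethyl(propan-2-yloxy)silyl]methyl}oxolan-2-one (all-cis)
Conditions: H2 (5 bar), 5% Rh/Al2O3, EtOAc, rt
Reagents that add atoms: none
Why: Heterogeneous hydrogenation: the butenolide adsorbs through the face opposite the C2 aryl group and both hydrogens are delivered syn from that face, so H3 (and H4) end up cis to H2. Rhodium on alumina is chosen because it saturates hindered alkenes at low pressure with little hydrogenolysis of the allylic–benzylic C2–O1 bond, and the neutral medium keeps C2 from racemising.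

Step 15
Reactants: 22 (3R,4S,5R)-5-DHB-3-(G-methyl)-4-{[dimethyl(propan-2-yloxy)silyl]methyl}oxolan-2-one
Product: 23 (3S,4R,5R)-5-DHB-3-(G-methyl)-3-hydroxy-4-{[dimethyl(propan-2-yloxy)silyl]methyl}oxolan-2-one
Conditions: KN(SiMe3)2 (1.3 equiv), THF, −78 °C; 3-phenyl-2-(phenylsulfonyl)oxaziridine, −78 °C; aq. NH4Cl
Reagents that add atoms: 3-phenyl-2-(phenylsulfonyl)oxaziridine, O=S(=O)(c1ccccc1)N1OC1c1ccccc1
Why: Davis enolate oxidation: the potassium enolate is planar at C4 and the oxaziridine transfers oxygen to the face opposite the C3 silylmethyl and C2 aryl groups, which both sit on the other face. OH4 therefore lands cis to H3 and H2 and the benzyl group is pushed to the substituted face; C2 and C3 carry no hydrogen that this base can remove.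

Step 16
Reactants: 23 (3S,4R,5R)-5-DHB-3-(G-methyl)-3-hydroxy-4-{[dimethyl(propan-2-yloxy)silyl]methyl}oxolan-2-one
Product: 24 (3S,4R,5R)-5-DHB-3-(G-methyl)-4-{[dimethyl(propan-2-yloxy)silyl]methyl}oxolane-2,3-diol (both anomers, used crude)
Conditions: iBu2AlH (3 equiv), CH2Cl2, −78 °C; aq. potassium sodium tartrate
Reagents that add atoms: none
Why: Half-reduction of the lactone: the tetrahedral aluminium alkoxide is stable at −78 °C and gives the lactol on work-up; the tertiary hydroxyl consumes one equivalent of hydride and is otherwise a spectator.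

Step 17
Reactants: 24 (3S,4R,5R)-5-DHB-3-(G-methyl)-4-{[dimethyl(propan-2-yloxy)silyl]methyl}oxolane-2,3-diol
Product: 25 (3S,4R,5R)-5-DHB-3-(G-methyl)-4-{[dimethyl(propan-2-yloxy)silyl]methyl}oxolan-3-ol
Conditions: Et3SiH (5 equiv), BF3·OEt2 (3 equiv), CH2Cl2, −78 → −50 °C
Reagents that add atoms: none
Why: Ionic hydrogenation of the lactol: BF3·OEt2 generates the cyclic oxocarbenium ion at C5 and Et3SiH delivers hydride; C5 becomes CH2, so no stereocentre is at stake, and the low temperature keeps the electron-rich C2–O1 bond from ionising.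

Step 18
Reactants: 25 (3S,4R,5R)-5-DHB-3-(G-methyl)-4-{[dimethyl(propan-2-yloxy)silyl]methyl}oxolan-3-ol
Product: 27 target (3S,4R,5R)-5-[(2R,3R)-2-(4-hydroxy-3-methoxyphenyl)-3-(hydroxymethyl)-7-methoxy-2,3-dihydro-1-benzofuran-5-yl]-3-[(4-hydroxy-3-methoxyphenyl)methyl]-4-(hydroxymethyl)oxolan-3-ol, via fluorosilane pentaol 26 (not isolated)
Conditions: Bu4NF (6 equiv), AcOH (6 equiv), THF, 0 °C → rt; then MeOH, KHCO3, 30% H2O2, rt
Reagents that add atoms: hydrogen peroxide, OO
Why: Fluoride cleaves the three silyl ethers and converts Si–OiPr into Si–F, with acetic acid buffering the phenoxides so that the cis-dihydrobenzofuran cannot open through a quinone methide. Basic peroxide then performs the Tamao oxidation in the same flask: hydroperoxide adds to silicon and the CH2 group migrates from silicon to oxygen, giving the C3 hydroxymethyl group without touching any stereocentre.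

## Compound list

1 | vanillin (4-hydroxy-3-methoxybenzaldehyde) | COc1cc(C=O)ccc1O | starting material
2 | 4-[(tert-butyldimethylsilyl)oxy]-3-methoxybenzaldehyde | COc1cc(C=O)ccc1O[Si](C)(C)C(C)(C)C | intermediate
3 | {4-[(tert-butyldimethylsilyl)oxy]-3-methoxyphenyl}methanol | COc1cc(CO)ccc1O[Si](C)(C)C(C)(C)C | intermediate
4 | methyl 4-hydroxy-3-iodo-5-methoxybenzoate | COC(=O)c1cc(I)c(O)c(OC)c1 | starting material
5 | methyl 4-(G-methoxy)-3-iodo-5-methoxybenzoate | COC(=O)c1cc(I)c(OCc2ccc(O[Si](C)(C)C(C)(C)C)c(OC)c2)c(OC)c1 | intermediate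
6 | ethyl diazoacetate | CCOC(=O)C=[N+]=[N-] | starting material
7 | ethyl 2-diazo-2-[2-(G-methoxy)-3-methoxy-5-(methoxycarbonyl)phenyl]acetate | CCOC(=O)C(=[N+]=[N-])c1cc(C(=O)OC)cc(OC)c1OCc1ccc(O[Si](C)(C)C(C)(C)C)c(OC)c1 | intermediate
8 | 3-ethyl 5-methyl (2R,3S)-2-G-7-methoxy-2,3-dihydro-1-benzofuran-3,5-dicarboxylate (2,3-cis) | COC(=O)c1cc(OC)c2c(c1)[C@H](C(=O)OCC)[C@H](c1ccc(O[Si](C)(C)C(C)(C)C)c(OC)c1)O2 | intermediate
9 | [(2R,3R)-2-G-7-methoxy-2,3-dihydro-1-benzofuran-3,5-diyl]dimethanol | OCc1cc(OC)c2c(c1)[C@H](CO)[C@H](c1ccc(O[Si](C)(C)C(C)(C)C)c(OC)c1)O2 | intermediate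
10 | (2R,3R)-2-G-3-(hydroxymethyl)-7-methoxy-2,3-dihydro-1-benzofuran-5-carbaldehyde | O=Cc1cc(OC)c2c(c1)[C@H](CO)[C@H](c1ccc(O[Si](C)(C)C(C)(C)C)c(OC)c1)O2 | intermediate
11 | (2R,3R)-2-G-3-{[(tert-butyldimethylsilyl)oxy]methyl}-7-methoxy-2,3-dihydro-1-benzofuran-5-carbaldehyde | O=Cc1cc(OC)c2c(c1)[C@H](CO[Si](C)(C)C(C)(C)C)[C@H](c1ccc(O[Si](C)(C)C(C)(C)C)c(OC)c1)O2 | intermediate
12 | [4-(bromomethyl)-2-methoxyphenoxy](tert-butyl)dimethylsilane | COc1cc(CBr)ccc1O[Si](C)(C)C(C)(C)C | intermediate
13 | ethynylmagnesium bromide | C#C[Mg]Br | starting material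
14 | tert-butyl[2-methoxy-4-(prop-2-yn-1-yl)phenoxy]dimethylsilane | C#CCc1ccc(O[Si](C)(C)C(C)(C)C)c(OC)c1 | intermediate
15 | (1S)-1-DHB-4-G-but-2-yn-1-ol | O[C@H](C#CCc1ccc(O[Si](C)(C)C(C)(C)C)c(OC)c1)c1cc(OC)c2c(c1)[C@H](CO[Si](C)(C)C(C)(C)C)[C@H](c1ccc(O[Si](C)(C)C(C)(C)C)c(OC)c1)O2 | intermediate
16 | (chloromethyl)(isopropoxy)dimethylsilane | CC(C)O[Si](C)(C)CCl | starting material
17 | [(isopropoxydimethylsilyl)methyl]magnesium chloride | CC(C)O[Si](C)(C)C[Mg]Cl | intermediate
18 | carbon dioxide | O=C=O | starting material
19 | (5S)-5-DHB-3-(G-methyl)-4-{[dimethyl(propan-2-yloxy)silyl]methyl}-2,5-dihydro-1,2-oxamagnesole | [Mg]1O[C@@H](c2cc(OC)c3c(c2)[C@H](CO[Si](C)(C)C(C)(C)C)[C@H](c2ccc(O[Si](C)(C)C(C)(C)C)c(OC)c2)O3)C(C[Si](C)(C)OC(C)C)=C1Cc1ccc(O[Si](C)(C)C(C)(C)C)c(OC)c1 | intermediate (not isolated)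
20 | (2E,4S)-4-DHB-4-hydroxy-2-(G-methyl)-3-{[dimethyl(propan-2-yloxy)silyl]methyl}but-2-enoic acid (carboxyl and carbinol carbon cis) | OC(=O)/C(Cc1ccc(O[Si](C)(C)C(C)(C)C)c(OC)c1)=C(/C[Si](C)(C)OC(C)C)[C@@H](O)c1cc(OC)c2c(c1)[C@H](CO[Si](C)(C)C(C)(C)C)[C@H](c1ccc(O[Si](C)(C)C(C)(C)C)c(OC)c1)O2 | intermediate (not isolated)
21 | (5S)-5-DHB-3-(G-methyl)-4-{[dimethyl(propan-2-yloxy)silyl]methyl}furan-2(5H)-one | O=C1O[C@@H](c2cc(OC)c3c(c2)[C@H](CO[Si](C)(C)C(C)(C)C)[C@H](c2ccc(O[Si](C)(C)C(C)(C)C)c(OC)c2)O3)C(C[Si](C)(C)OC(C)C)=C1Cc1ccc(O[Si](C)(C)C(C)(C)C)c(OC)c1 | intermediate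
22 | (3R,4S,5R)-5-DHB-3-(G-methyl)-4-{[dimethyl(propan-2-yloxy)silyl]methyl}oxolan-2-one (all-cis) | O=C1O[C@@H](c2cc(OC)c3c(c2)[C@H](CO[Si](C)(C)C(C)(C)C)[C@H](c2ccc(O[Si](C)(C)C(C)(C)C)c(OC)c2)O3)[C@@H](C[Si](C)(C)OC(C)C)[C@H]1Cc1ccc(O[Si](C)(C)C(C)(C)C)c(OC)c1 | intermediate
23 | (3S,4R,5R)-5-DHB-3-(G-methyl)-3-hydroxy-4-{[dimethyl(propan-2-yloxy)silyl]methyl}oxolan-2-one | O=C1O[C@@H](c2cc(OC)c3c(c2)[C@H](CO[Si](C)(C)C(C)(C)C)[C@H](c2ccc(O[Si](C)(C)C(C)(C)C)c(OC)c2)O3)[C@@H](C[Si](C)(C)OC(C)C)[C@@]1(O)Cc1ccc(O[Si](C)(C)C(C)(C)C)c(OC)c1 | intermediate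
24 | (3S,4R,5R)-5-DHB-3-(G-methyl)-4-{[dimethyl(propan-2-yloxy)silyl]methyl}oxolane-2,3-diol (both C2 anomers) | OC1O[C@@H](c2cc(OC)c3c(c2)[C@H](CO[Si](C)(C)C(C)(C)C)[C@H](c2ccc(O[Si](C)(C)C(C)(C)C)c(OC)c2)O3)[C@@H](C[Si](C)(C)OC(C)C)[C@@]1(O)Cc1ccc(O[Si](C)(C)C(C)(C)C)c(OC)c1 | intermediate
25 | (3S,4R,5R)-5-DHB-3-(G-methyl)-4-{[dimethyl(propan-2-yloxy)silyl]methyl}oxolan-3-ol | C1O[C@@H](c2cc(OC)c3c(c2)[C@H](CO[Si](C)(C)C(C)(C)C)[C@H](c2ccc(O[Si](C)(C)C(C)(C)C)c(OC)c2)O3)[C@@H](C[Si](C)(C)OC(C)C)[C@@]1(O)Cc1ccc(O[Si](C)(C)C(C)(C)C)c(OC)c1 | intermediate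
26 | (3S,4R,5R)-4-{[fluoro(dimethyl)silyl]methyl}-5-[(2R,3R)-2-(4-hydroxy-3-methoxyphenyl)-3-(hydroxymethyl)-7-methoxy-2,3-dihydro-1-benzofuran-5-yl]-3-[(4-hydroxy-3-methoxyphenyl)methyl]oxolan-3-ol | C1O[C@@H](c2cc(OC)c3c(c2)[C@H](CO)[C@H](c2ccc(O)c(OC)c2)O3)[C@@H](C[Si](C)(C)F)[C@@]1(O)Cc1ccc(O)c(OC)c1 | intermediate (not isolated)
27 | (3S,4R,5R)-5-[(2R,3R)-2-(4-hydroxy-3-methoxyphenyl)-3-(hydroxymethyl)-7-methoxy-2,3-dihydro-1-benzofuran-5-yl]-3-[(4-hydroxy-3-methoxyphenyl)methyl]-4-(hydroxymethyl)oxolan-3-ol (CNP0284796.1) | COc1cc(C[C@@]2(O)CO[C@@H](c3cc(OC)c4c(c3)[C@H](CO)[C@H](c3ccc(O)c(OC)c3)O4)[C@H]2CO)ccc1O | target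

## Step count and least certain steps

Total: 18 steps. Longest linear sequence: 15 steps (1 → 2 → 3 → 5 → 7 → 8 → 9 → 10 → 11 → 15 → 21 → 22 → 23 → 25 → 27, that is steps 1–8, 11 and 13–18).

**Step 13 (key step).** The most likely failure is incomplete carbomagnesiation. The α-silyl Grignard reagent is a weak nucleophile, the alkyne is internal, and its CH2 group (benzylic and propargylic) can be deprotonated, so isomerisation to the allene and recovery of 15 may compete. Loss of silicon from the vinylogous α-silyl lactone during the acidic quench is a second risk.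
Fallback, from 11 and back to the route at 21: under the conditions of step 11, methyl propiolate is added to 11 to give the hydroxy ynoate F1. The organocopper reagent made from 17 and CuBr·SMe2 adds syn to the ynoate at −78 °C (carbon to C3), the alkenylcopper is quenched with iodine, and the cis hydroxy ester lactonises on mild acid to the C4-iodo butenolide F2. Negishi coupling of F2 with the benzylzinc bromide F3 (from 12, Zn dust and LiCl) under Pd(PPh3)4 installs the C4 benzyl group and gives 21.

**Step 14.** Saturation of the hindered tetrasubstituted alkene competes with hydrogenation of the three electron-rich arenes and with hydrogenolysis of the allylic–benzylic C2–O1 bond, because rhodium is also active for both; the reaction may have to be stopped short of full conversion.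
Fallback, from 21 directly to 23 (replacing steps 14 and 15): a Mukaiyama-type reductive hydroxylation with Mn(dpm)3 (dpm = dipivaloylmethanate), PhSiH3 and O2 in iPrOH–CH2Cl2 at 0 °C. Hydrogen-atom transfer to C3 from the face opposite the C2 aryl group gives the C4 radical, which takes up oxygen anti to the C3 side chain to give the hydroperoxide F4; P(OEt)3 reduces F4 to 23.

**Step 17.** The Lewis acid may ionise the C2–O1 bond, which is benzylic and para to the ring-A ether oxygen. That would epimerise C2 to the less crowded 2,3-trans ether or lead to reductive ring opening; the strain of the all-cis ring provides the driving force.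
Fallback, from 23 and back to the route at 25 (replacing steps 16 and 17): LiBH4 in THF (0 °C → rt) opens the lactone to the triol F5. TsCl in pyridine sulfonylates only the primary C5 hydroxyl to give the tosylate F6, whose C2 hydroxyl displaces the sulfonate on gentle warming (5-exo-tet) and closes the ether with the C2–O bond intact, giving 25.

**Step 11.** Facial selectivity may be insufficient or of the wrong sense for this hindered, electron-rich aldehyde, and the skipped aryl alkyne 14 may isomerise to the allene in the presence of the zinc bases.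
Fallback, from 11 and back to the route at 15: the same zinc–ProPhenol system with trimethylsilylacetylene, a robust alkyne for this reaction, gives the silyl alkynol F7. AgNO3 (cat.) in aqueous acetone removes only the alkynyl silyl group to give the terminal alkynol F8. Its alkoxide–acetylide (EtMgBr, 2 equiv) is benzylated at carbon by 12 under CuBr·SMe2 catalysis to give 15.

**Step 4.** The ortho-alkoxy aryl iodide may undergo oxidative addition and coupling slowly, so that decomposition of the diazo ester at palladium (carbene dimerisation) outruns the cross-coupling.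
Fallback, from 5 and back to the route at 7: Negishi coupling of 5 with commercial (2-ethoxy-2-oxoethyl)zinc bromide [Pd2(dba)3, XPhos, THF] gives the arylacetate F9. Regitz diazo transfer (4-acetamidobenzenesulfonyl azide, DBU, dry MeCN, 0 °C) then gives 7.

## Further compounds

F1 | step 13 | methyl (4S)-4-DHB-4-hydroxybut-2-ynoate | COC(=O)C#C[C@@H](O)c1cc(OC)c2c(c1)[C@H](CO[Si](C)(C)C(C)(C)C)[C@H](c1ccc(O[Si](C)(C)C(C)(C)C)c(OC)c1)O2
F2 | step 13 | (5S)-5-DHB-3-iodo-4-{[dimethyl(propan-2-yloxy)silyl]methyl}furan-2(5H)-one | O=C1O[C@@H](c2cc(OC)c3c(c2)[C@H](CO[Si](C)(C)C(C)(C)C)[C@H](c2ccc(O[Si](C)(C)C(C)(C)C)c(OC)c2)O3)C(C[Si](C)(C)OC(C)C)=C1I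
F3 | step 13 | (G-methyl)zinc bromide | Br[Zn]Cc1ccc(O[Si](C)(C)C(C)(C)C)c(OC)c1
F4 | step 14 | (3S,4R,5R)-5-DHB-3-(G-methyl)-3-hydroperoxy-4-{[dimethyl(propan-2-yloxy)silyl]methyl}oxolan-2-one | O=C1O[C@@H](c2cc(OC)c3c(c2)[C@H](CO[Si](C)(C)C(C)(C)C)[C@H](c2ccc(O[Si](C)(C)C(C)(C)C)c(OC)c2)O3)[C@@H](C[Si](C)(C)OC(C)C)[C@@]1(OO)Cc1ccc(O[Si](C)(C)C(C)(C)C)c(OC)c1
F5 | step 17 | (2S,3R,4R)-4-DHB-2-(G-methyl)-3-{[dimethyl(propan-2-yloxy)silyl]methyl}butane-1,2,4-triol | O[C@@H](c1cc(OC)c2c(c1)[C@H](CO[Si](C)(C)C(C)(C)C)[C@H](c1ccc(O[Si](C)(C)C(C)(C)C)c(OC)c1)O2)[C@@H](C[Si](C)(C)OC(C)C)[C@](O)(CO)Cc1ccc(O[Si](C)(C)C(C)(C)C)c(OC)c1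
F6 | step 17 | (2S,3R,4R)-4-DHB-2-(G-methyl)-2,4-dihydroxy-3-{[dimethyl(propan-2-yloxy)silyl]methyl}butyl 4-methylbenzenesulfonate | O[C@@H](c1cc(OC)c2c(c1)[C@H](CO[Si](C)(C)C(C)(C)C)[C@H](c1ccc(O[Si](C)(C)C(C)(C)C)c(OC)c1)O2)[C@@H](C[Si](C)(C)OC(C)C)[C@](O)(COS(=O)(=O)c1ccc(C)cc1)Cc1ccc(O[Si](C)(C)C(C)(C)C)c(OC)c1
F7 | step 11 | (1S)-1-DHB-3-(trimethylsilyl)prop-2-yn-1-ol | O[C@H](C#C[Si](C)(C)C)c1cc(OC)c2c(c1)[C@H](CO[Si](C)(C)C(C)(C)C)[C@H](c1ccc(O[Si](C)(C)C(C)(C)C)c(OC)c1)O2
F8 | step 11 | (1R)-1-DHB-prop-2-yn-1-ol (same spatial arrangement as 15) | O[C@H](C#C)c1cc(OC)c2c(c1)[C@H](CO[Si](C)(C)C(C)(C)C)[C@H](c1ccc(O[Si](C)(C)C(C)(C)C)c(OC)c1)O2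
F9 | step 4 | ethyl 2-[2-(G-methoxy)-3-methoxy-5-(methoxycarbonyl)phenyl]acetate | CCOC(=O)Cc1cc(C(=O)OC)cc(OC)c1OCc1ccc(O[Si](C)(C)C(C)(C)C)c(OC)c1
A1 | alternative 1 | (4R,5R)-5-DHB-4-{[(tert-butyldimethylsilyl)oxy]methyl}-3-methylideneoxolan-2-one (4,5-cis) | C=C1C(=O)O[C@@H](c2cc(OC)c3c(c2)[C@H](CO[Si](C)(C)C(C)(C)C)[C@H](c2ccc(O[Si](C)(C)C(C)(C)C)c(OC)c2)O3)[C@H]1CO[Si](C)(C)C(C)(C)C
A2 | alternative 1 | methyl (2E)-4-[(tert-butyldimethylsilyl)oxy]-2-[(4,4,5,5-tetramethyl-1,3,2-dioxaborolan-2-yl)methyl]but-2-enoate (silyloxymethyl cis to the borylmethyl group) | COC(=O)/C(CB1OC(C)(C)C(C)(C)O1)=C/CO[Si](C)(C)C(C)(C)C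
A3 | alternative 2 | methyl (2R,3S)-2-G-7-methoxy-5-[(2R,3R,4S)-4-(G-methyl)-3-{[(tert-butyldimethylsilyl)oxy]methyl}-4-[(trimethylsilyl)oxy]oxolan-2-yl]-2,3-dihydro-1-benzofuran-3-carboxylate | COc1cc(C[C@@]2(O[Si](C)(C)C)CO[C@@H](c3cc(OC)c4c(c3)[C@H](C(=O)OC)[C@H](c3ccc(O[Si](C)(C)C(C)(C)C)c(OC)c3)O4)[C@H]2CO[Si](C)(C)C(C)(C)C)ccc1O[Si](C)(C)C(C)(C)C
A4 | alternative 2 | methyl 2-diazo-2-{2-(G-methoxy)-3-methoxy-5-[(2R,3R,4S)-4-(G-methyl)-3-{[(tert-butyldimethylsilyl)oxy]methyl}-4-[(trimethylsilyl)oxy]oxolan-2-yl]phenyl}acetate | COc1cc(C[C@@]2(O[Si](C)(C)C)CO[C@@H](c3cc(OC)c(OCc4ccc(O[Si](C)(C)C(C)(C)C)c(OC)c4)c(c3)C(=[N+]=[N-])C(=O)OC)[C@H]2CO[Si](C)(C)C(C)(C)C)ccc1O[Si](C)(C)C(C)(C)C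
A5 | alternative 3 | 4-[(2R,3R)-3-{[(tert-butyldimethylsilyl)oxy]methyl}-5-(1,3-dioxolan-2-yl)-7-methoxy-2,3-dihydro-1-benzofuran-2-yl]-2-methoxyphenyl 2,2-dimethylpropanoate | O1CCOC1c1cc(OC)c2c(c1)[C@H](CO[Si](C)(C)C(C)(C)C)[C@H](c1ccc(OC(=O)C(C)(C)C)c(OC)c1)O2
A6 | alternative 3 | 4-[(1S,2R)-3-[(tert-butyldimethylsilyl)oxy]-2-[5-(1,3-dioxolan-2-yl)-2-hydroxy-3-methoxyphenyl]-1-hydroxypropyl]-2-methoxyphenyl 2,2-dimethylpropanoate | O1CCOC1c1cc(OC)c(O)c(c1)[C@H](CO[Si](C)(C)C(C)(C)C)[C@@H](c1ccc(OC(=O)C(C)(C)C)c(OC)c1)O
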